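The runs come from a simulation with constants of no real substance.

The chair opened by asking which flask ends with the most monomer in chains.

| setting | east | north-east | west | teal | green | amber | red |
|---|---|---|---|---|---|---|---|
| free monomer | 0.20 M | 0.20 M | 0.30 M | 0.20 M | 0.20 M | 0.20 M | 0.20 M |
| initiator | 0.5 mol% | 0.79 mol% | 0.36 mol% | 0.36 mol% | 0.36 mol% | 0.36 mol% | 0.36 mol% |
| temperature | 45 °C | 78 °C | 45 °C |  | 60 °C | 30 °C | 90 °C |
| remark | run made earlier | run made earlier | run made earlier | at 90 °C until 2.0 min, from then on at 30 °C |  |  |  |
| time |  |  |  | 2.5 min | 2.5 min | 2.5 min | 2.5 min |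

- east (time / min: monomer in chains / %, free monomer / %): 0.667: 40, 31; 1.33: 37, 13; 2.00: 25, 8; 3.00: 19, 0
- north-east (time / s: monomer in chains / %, free monomer / %): 10.0: 15, 18; 20.0: 3, 13; 40.0: 1, 12
- west (time / min: monomer in chains / %, free monomer / %): 0.333: 30, 54; 0.500: 35, 40; 0.833: 35, 21; 2.00: 22, 6; 3.00: 14, 1

(readings scatter by 1.5 percentage points)

1. the best flask by amount of monomer in chains, in percent of the free monomer charged; "all alike" if 1.5 percentage points covers them all (teal / green / amber / red / all alike)
2. amount of monomer in chains at the end, in percent of the free monomer charged, teal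
3. amount of monomer in chains at the end, in percent of the free monomer charged, green
4. amount of monomer in chains at the end, in percent of the free monomer charged, amber
5. amount of monomer in chains at the end, in percent of the free monomer charged, red

The kineticist proposed reading the tails of the runs, where monomer in chains falls, and counted that fall as pseudo-first-order, with free monomer down to 13% at 1.33 min in the east run. That run falls from 37% to 19% by 3.00 min, a loss rate of 0.399 min⁻¹ at 45 °C. The north-east run falls from 15% to 3% between 10.0 s and 20.0 s, a rate of 9.66 min⁻¹ at 78 °C, though she warned that the lower reading carries a scatter of 1.5 percentage points.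

Taking the logarithm of the rate as straight in temperature, she put amber at 0.0938 min⁻¹. That gives 7.39 min for the chain half-life, the time in which monomer in chains halves once no more is being made, ln(2) over the loss rate. The same line gave green 1.70 min⁻¹, so 0.408 min, and the 90 °C of red and early teal 0.0225 min.

Amber's half-life is longer than the 2.5 min asked, she said, while 6.13 half-lives fit into green, 111 into red, and 88.8 into teal before its cooling. She committed to amber, near the east run's first reading of 40%.

The forecaster reported amber, with 37% for amber, a little below her figure, then 2% for green, 0% for teal and 0% for red. On teal the forecast says: “Cooling teal at 2 min cannot restart growth.”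

The simulation gives amber: amber holds 39.2%, teal 0.00858% and red 0%.

    2 growing radical → dead chain (k = 4.00 × 10⁶ M⁻¹ s⁻¹, Ea = 16.0 kJ mol⁻¹)
    initiator → 2 initiating radical (k = 0.0530 s⁻¹, Ea = 97.0 kJ mol⁻¹)
    free monomer + initiating radical → growing radical + monomer in chains (k = 5.10 × 10⁵ M⁻¹ s⁻¹, Ea = 23.0 kJ mol⁻¹)
    free monomer → decomposition product (k = 3.10 × 10⁻⁵ s⁻¹, Ea = 97.0 kJ mol⁻¹)
    free monomer + monomer in chains → side product (k = 0.190 M⁻¹ s⁻¹, Ea = 51.0 kJ mol⁻¹)
    monomer in chains → over-reaction product (k = 0.0410 s⁻¹, Ea = 84.0 kJ mol⁻¹)
    free monomer + growing radical → monomer in chains + growing radical, rate k7*[growing radical]*[free monomer] (k = 20000 M⁻¹ s⁻¹, Ea = 19.0 kJ mol⁻¹)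
    (constants at 60 °C)

Amber ends with 8.46% of over-reaction product beside 27.3% of free monomer, and green holds 0.538%. The kineticist's chain half-life for amber stays an estimate from the earlier runs: 7.39 min, run on from amber's 39.2% for a further 22.5 min, gives 4.75%. Left until 25.0 min, amber holds 3.63%.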